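## The problem

Mollicellin A (25) is a depsidone. Ring A (the formyl benzoate ring, numbered C1 carboxyl carbon to C6 methyl carbon) and ring B (chromanone numbering) are joined by an ether oxygen and an ester, so that a seven-membered dioxepinone lies between them; ring B is also fused to a 2,2-dimethylpyran-4-one. There is no stereocentre, so the difficulty is regiochemical and steric. Ring A is pentasubstituted, with carboxyl (C1), ether oxygen (C2), formyl (C3) and hydroxyl (C4) on four neighbouring carbons. The ether links two carbons that are each flanked on both sides: ring A C2 lies between carboxyl and formyl, ring B C6 between the C5 methyl and the C7 ester oxygen. Ring B carries three oxygens (O6, O7 and the pyran O1) that must each go to a different partner, and its acyl carbon sits next to the methyl group. The aryl lactone is opened by alkoxides, the salicylaldehyde is sensitive to reduction and to nucleophiles, the chromanone is enolisable and is attacked by organometallics, and the hydroxyquinol stage of ring B is air-sensitive. The feature that opens a short route is that ring A atoms C3–C4–C5–C6 (formyl carbon, oxygen, hydrogen, methyl) are the C3–C6 diene of 4-hydroxy-6-methyl-2-pyrone, while C1 and C2 carry an acceptor (carboxyl) and a donor (aryloxy) on adjacent carbons, which are the two ends of a polarised alkyne.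

## Retrosynthesis

**Lactone C–O bond and last deprotection (25 ⇐ 24 ⇐ 23).** The final operation is cleavage of the ring A methyl ether of 24, which is selective because that ether is ortho to the formyl group. Before it, the ester C–O bond of the seven-membered ring is cut to give hydroxy acid 23. Closure through the ester is preferred to closure through the ether, since the latter would require substitution at a ring B carbon flanked on both sides. The free acid is chosen over an alkyl ester because an aryl ester is the better acyl donor, so transesterification by a phenoxide lies on the ring-opened side. The forward step must therefore activate the acid irreversibly, under dilution. Keeping the ring A oxygen methylated leaves only one phenol in 23.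

**Unmasking (23 ⇐ 22 ⇐ 21).** Acid 23 is drawn back to 22, which carries a benzyl ether on O7 and a benzyl ester on ring A, so that one hydrogenolysis frees both partners of the lactonisation. Compound 22 comes from 21, in which the formyl group is a dimethyl acetal and the chromanone carbonyl is a silyl enol ether; one aqueous acid treatment removes both masks. The benzyl ester replaces a simple alkyl ester for the reason given above. The enol ether is required because the alkyne is made with an alkyllithium, which a free aryl ketone would not survive.

**Ring A by cycloaddition (21 ⇐ 14 + 19).** Ring A bonds C2–C3 and C1–C6 are cut, giving pyrone 19 and aryloxypropiolate 14. This removes a whole ring and leaves no substitution to perform on a crowded arene: the ether, the masked formyl group, the oxygen, the methyl and the carboxyl are all delivered by the two partners. The neighbouring option, etherification of a preformed ring A halide, would first require that hexasubstituted pattern to be built. The forward reaction must be a [4+2] addition with a single regiochemical outcome, followed by decarboxylative aromatisation. The acetal (rather than a free formyl group) keeps the diene nucleophilic at C3 and prevents the formyl group acting as a heterodiene.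

**Push-pull alkyne (14 ⇐ 10 ⇐ 9 ⇐ 7 + 8 + 11).** The alkyne C–CO bond is cut to benzyl chloroformate 11 and an aryloxyacetylide, which is traced to the (E)-1,2-dichlorovinyl ether 9, made from phenol 7 and trichloroethylene 8. Enol ether 10 is inserted between 9 and the lithiation. This sequence makes the aryl–O–C(sp) bond from the phenol without any metal-catalysed coupling at the hindered O6. It asks only that the other functions of ring B tolerate an alkyllithium at low temperature.

**Ring B (7 ⇐ 6 ⇐ 3 + 4; 3 ⇐ 1).** Phenol 7 comes from catechol 6 by alkylation of the more acidic, unhindered O7 (para to the ketone). The pyranone ring of 6 is cut at the aryl–acyl bond and at O1–C2, giving triol 3 and 3-methylbut-2-enoic acid 4. The triol comes from aldehyde 1 by exchange of formyl for hydroxyl, so the oxygenation pattern is fixed by the position of the formyl group in 1. The forward annulation must acylate 3 at the position between the C4 hydroxyl and the methyl group.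

**Diene (19 ⇐ 18 ⇐ 17 ⇐ 15).** The acetal is cut to aldehyde 18, the C4–OMe bond to chloride 17, and the formyl C–C bond and the C4–Cl bond together to 4-hydroxy-6-methyl-2-pyrone 15. One chloroformylation installs both the C3 carbon and a leaving group at C4, so that the ring A oxygen substituent is introduced by a simple addition–elimination.

## Roads not taken

**Alternative 1:** The cut lies in the pyran ring of ring B: bonds O1–C2 and C3–C4 are disconnected to 4,5-bis(benzyloxy)-2-hydroxy-6-methylbenzaldehyde A2 and 2-methylpropene A3. In the forward step Sc(OTf)3 and an orthoester would turn A2 into a methoxy-substituted ortho-quinone methide, which A3 captures to give racemic chroman A1 with C4 as a methyl ether.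
- Merits: the pyran is annulated under mild Lewis acid catalysis and its position is fixed by the aldehyde carbon. In this respect it is cleaner than step 2 of the present route, which uses hot strong acid on an air-sensitive triol and relies on an intrinsic site preference.
- Weak points: the step builds only the peripheral ring, leaving ring A, the hindered ether and the lactone unsolved. C4 arrives at the wrong oxidation level, so an ether cleavage and an oxidation are needed where the acid annulation gives the ketone directly. The two benzyl ethers of A1 are not differentiated. A2 needs the same oxygenation pattern as 6 plus a formyl group.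
- Comparison: against the better regiochemical definition, the chosen plan sets a one-step annulation, a Hoesch/Kabbe fallback and a shorter ring B sequence. The alternative offers nothing for the central problem.

**Alternative 2:** Ring A bonds C1–C2, C3–C4 and C5–C6 are cut, giving diyne A5 (6-[(3,3-diethoxyprop-1-yn-1-yl)oxy]-2,2,5-trimethyl-4-oxochroman-7-yl but-2-ynoate) and ethoxyacetylene A6. A cationic monovalent rhodium catalyst, [Rh(cod)2]BF4 with BINAP, would cyclotrimerise them to A4, the ethyl ether diethyl acetal of the target, closing ring A and the seven-membered ring together.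
- Merits: this is the most convergent road. Ether, ester, ring A and all its substituents are present after one step and only an acetal hydrolysis and a dealkylation remain; in step count after the key step it is better than the present plan.
- Weak points: the orientation of A6 (ethoxy at C4 or C5) is not controlled by the tether. A seven-membered ring must form from a diyne with a six-atom tether, which is slow, so oligomerisation of A6 competes. A5 contains an aryl ynoate (an activated ester) and an ynol ether acetal next to each other. Making A5 needs an aryloxyacetylide in the presence of a ketone and that aryl ester, a harder version of the problem solved here by enol ether 10.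
- Comparison: the chosen plan sets against the higher convergence a two-component thermal reaction with one regiochemical variable, which both partners bias in the same direction, and a stable, isolable alkyne 14.

**Alternative 3:** The cut is at the ester C–O bond and ring A bond C1–C6. Heating 6-(2,4-dioxopentyl)-2,2-dimethyl-4H-1,3-dioxin-4-one A8 with 6-bromo-7-hydroxy-2,2,5-trimethylchroman-4-one A9 would release an acylketene that acylates O7. Base and then acid would fold the resulting aryl trioxooctanoate by aldol condensation into orsellinate ester A7.
- Merits: it is short, needs no protecting group on ring A, and forms the ester under neutral thermal conditions in the key step, where the present route needs three operations between cycloaddition and lactone.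
- Weak points: the road then needs an intramolecular aryl ether closure at a bromide flanked by methyl and acyloxy, to form the seven-membered ring. It also needs a late formylation of ring A with C3 and C5 both ortho to the free hydroxyl. The aryl ester can be expelled as phenoxide during the base-mediated aromatisation. The bromination that gives A9 must distinguish C6 from C8.
- Comparison: the chosen plan is longer, but the ether and the formyl group are fixed by construction before the ring is closed, and the final closure is an acylation.

Key step: step 10

Assumption: 2,4-dihydroxy-6-methylbenzaldehyde 1 is taken as a purchased compound; it is the Vilsmeier–Haack formylation product of orcinol, which could be used instead at the cost of one step.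

## Route

**Step 1**
Reactants: 1 2,4-dihydroxy-6-methylbenzaldehyde
Product: 3 6-methylbenzene-1,2,4-triol, via aryl formate 2 (not isolated)
Conditions: H2O2 (30% aq.), NaOH, H2O, 0 °C → rt, Ar; then HCl, Na2S2O4 wash
Reagents that add atoms: hydrogen peroxide, OO
Why: Dakin oxidation: the hydroperoxide adduct of the aldehyde rearranges by aryl migration, which ortho and para hydroxyls accelerate, to formate 2, and this is hydrolysed in the same medium. Exclusion of air and a reductive work-up protect the triol, which is used directly in step 2.

**Step 2**
Reactants: 3 6-methylbenzene-1,2,4-triol; 4 3-methylbut-2-enoic acid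
Product: 6 6,7-dihydroxy-2,2,5-trimethylchroman-4-one, via aryl enone 5 (not isolated)
Conditions: P2O5/MeSO3H, 70 °C, Ar
Reagents that add atoms: none
Why: Friedel–Crafts acylation is expected at the free position para to the C2 hydroxyl and ortho to the C4 hydroxyl, the site preferred in hydroxyquinols and in orcinol, rather than between two oxygens. The only hydroxyl next to the new acyl group then closes the pyranone by oxa-Michael addition to enone 5; this is the standard one-pot chromanone synthesis from phenols.

**Step 3**
Reactants: 6 6,7-dihydroxy-2,2,5-trimethylchroman-4-one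
Product: 7 7-(benzyloxy)-6-hydroxy-2,2,5-trimethylchroman-4-one
Conditions: BnBr (1.05 equiv), K2CO3 (1.1 equiv), DMF, rt
Reagents that add atoms: benzyl bromide, BrCc1ccccc1
Why: Williamson etherification with one equivalent of weak base should alkylate the 7-hydroxyl, which is para to the ketone and hence the more acidic, and is unhindered. The 6-hydroxyl is flanked by the methyl group; the selectivity follows the 4-O-alkylation of 3,4-dihydroxyaryl ketones and aldehydes.

**Step 4**
Reactants: 7 7-(benzyloxy)-6-hydroxy-2,2,5-trimethylchroman-4-one; 8 trichloroethylene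
Product: 9 7-(benzyloxy)-6-{[(E)-1,2-dichloroethenyl]oxy}-2,2,5-trimethylchroman-4-one
Conditions: K2CO3, DMF, 70 °C
Reagents that add atoms: none
Why: Base converts trichloroethylene into dichloroacetylene, to which the phenoxide adds in anti fashion to give the (E)-dichlorovinyl ether. This is the established entry to aryl ynol ethers, and the small linear electrophile tolerates the hindered O6.

**Step 5**
Reactants: 9 7-(benzyloxy)-6-{[(E)-1,2-dichloroethenyl]oxy}-2,2,5-trimethylchroman-4-one
Product: 10 {[7-(benzyloxy)-6-{[(E)-1,2-dichloroethenyl]oxy}-2,2,5-trimethyl-2H-chromen-4-yl]oxy}(tert-butyl)dimethylsilane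
Conditions: TBSOTf, Et3N, CH2Cl2, 0 °C → rt
Reagents that add atoms: tert-butyldimethylsilyl trifluoromethanesulfonate, CC(C)(C)[Si](C)(C)OS(=O)(=O)C(F)(F)F
Why: Soft enolisation toward C3, the only enolisable position, gives the silyl enol ether. It masks the ketone against the alkyllithium of step 6 and is removed later together with the acetal.

**Step 6**
Reactants: 10 {[7-(benzyloxy)-6-{[(E)-1,2-dichloroethenyl]oxy}-2,2,5-trimethyl-2H-chromen-4-yl]oxy}(tert-butyl)dimethylsilane; 11 benzyl chloroformate
Product: 14 benzyl 3-({7-(benzyloxy)-4-[(tert-butyldimethylsilyl)oxy]-2,2,5-trimethyl-2H-chromen-6-yl}oxy)prop-2-ynoate, via chloroethynyl ether 12 (not isolated), via lithium aryloxyacetylide 13 (not isolated)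
Conditions: n-BuLi (2.2 equiv), THF, −78 → −40 °C; then transfer into ClCO2Bn (1.5 equiv), THF, −78 °C
Reagents that add atoms: none
Why: The first equivalent of n-BuLi eliminates HCl to give chloroalkyne 12 and the second exchanges chlorine for lithium to give acetylide 13. Inverse addition to the chloroformate should give the ynoate by C-acylation; the silyl enol ether and the benzyl ether are inert at −78 °C. An aryl ynol ether has no β-hydrogen for retro-ene cleavage, so 14 should be isolable.

**Step 7**
Reactants: 15 4-hydroxy-6-methyl-2H-pyran-2-one
Product: 17 4-chloro-6-methyl-2-oxo-2H-pyran-3-carbaldehyde, via C3 iminium chloride 16 (not isolated)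
Conditions: POCl3, DMF, 0 → 60 °C; then ice-water
Reagents that add atoms: N,N-dimethylformamide, CN(C)C=O; phosphoryl chloride, O=P(Cl)(Cl)Cl; water, O
Why: Vilsmeier–Haack chloroformylation of a cyclic 4-hydroxy-2-pyranone, as with 4-hydroxycoumarin: the chloroiminium ion attacks the nucleophilic C3 and the 4-hydroxyl is replaced by chloride. Iminium salt 16 is hydrolysed on work-up.

**Step 8**
Reactants: 17 4-chloro-6-methyl-2-oxo-2H-pyran-3-carbaldehyde
Product: 18 4-methoxy-6-methyl-2-oxo-2H-pyran-3-carbaldehyde
Conditions: NaOMe (1.0 equiv), MeOH, −20 → 0 °C
Reagents that add atoms: sodium methoxide, C[O-].[Na+]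
Why: Addition–elimination at C4, which is activated by both the formyl and the lactone carbonyl, is the usual reaction of 4-chloro-3-formyl pyranones and coumarins with heteroatom nucleophiles. One equivalent at low temperature should keep methoxide from opening the lactone.

**Step 9**
Reactants: 18 4-methoxy-6-methyl-2-oxo-2H-pyran-3-carbaldehyde
Product: 19 3-(dimethoxymethyl)-4-methoxy-6-methyl-2H-pyran-2-one
Conditions: HC(OMe)3, MeOH, TsOH·H2O (cat.), rt; then NaHCO3
Reagents that add atoms: trimethyl orthoformate, COC(OC)OC; methanol, CO
Why: Acid-catalysed acetalisation is driven by the orthoformate as water scavenger. In methanol any exchange at the C4 methoxy group is degenerate, so only the aldehyde changes.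

**Step 10**
Reactants: 14 benzyl 3-({7-(benzyloxy)-4-[(tert-butyldimethylsilyl)oxy]-2,2,5-trimethyl-2H-chromen-6-yl}oxy)prop-2-ynoate; 19 3-(dimethoxymethyl)-4-methoxy-6-methyl-2H-pyran-2-one
Product: 21 benzyl 2-({7-(benzyloxy)-4-[(tert-butyldimethylsilyl)oxy]-2,2,5-trimethyl-2H-chromen-6-yl}oxy)-3-(dimethoxymethyl)-4-methoxy-6-methylbenzoate, via oxabicyclooctadienone adduct 20 (not isolated)
Conditions: 19 (3 equiv), mesitylene, BHT (cat.), 160 °C, sealed tube, Ar
Reagents that add atoms: none
Why: Proposed new method: a thermal, concerted but asynchronous [4+2] addition across C3 and C6 of pyrone 19 is expected, in which the nucleophilic C3 (the position where 4-methoxy-2-pyrones react with electrophiles) bonds to the electrophilic alkyne carbon that carries the aryloxy group and is β to the ester, while C6 bonds to the ester-bearing carbon; the 2-oxabicyclo[2.2.2]octadienone 20 then loses CO2 by cycloreversion to give the benzene ring. The closest known reaction type is the Diels–Alder/decarboxylation of 4-methoxy-6-methyl-2-pyrone with propiolates and acetylenedicarboxylates to give benzoates, together with the addition of ynamines to 2-pyrones, in which the donor-bearing alkyne carbon likewise becomes attached to pyrone C3; a donor–acceptor ynol ether ester as dienophile and a 3-acetal-substituted pyrone have not been shown. Ring A is closed by an intermolecular [4+2] that forms the six-membered carbocycle with bonds C2–C3 and C1–C6 in one event, and no other ring is formed. The two bridgehead stereocentres of 20 arise as a racemic pair fixed by the bicycle and are erased on aromatisation, so no stereocontrol is required. The only selectivity needed is regiochemical, and it should be secured because both partners are polarised in the same sense: the C4 methoxy donor makes C3 the nucleophilic diene terminus, and the aryloxy donor and ester acceptor sit at opposite ends of the alkyne. The aryl ynol ether cannot fragment to a ketene and both ortho positions of its aryl group are blocked, the acetal keeps the diene electron-rich and removes a competing heterodiene, and the excess of the cheap pyrone is recoverable.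

**Step 11**
Reactants: 21 benzyl 2-({7-(benzyloxy)-4-[(tert-butyldimethylsilyl)oxy]-2,2,5-trimethyl-2H-chromen-6-yl}oxy)-3-(dimethoxymethyl)-4-methoxy-6-methylbenzoate
Product: 22 benzyl 2-{[7-(benzyloxy)-2,2,5-trimethyl-4-oxochroman-6-yl]oxy}-3-formyl-4-methoxy-6-methylbenzoate
Conditions: 1 M HCl, THF, rt
Reagents that add atoms: water, O
Why: Aqueous acid hydrolyses the electron-rich aryl dimethyl acetal and, by C-protonation and desilylation, the silyl enol ether in one operation. Benzyl ester, benzyl ether and diaryl ether are inert under these conditions.

**Step 12**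
Reactants: 22 benzyl 2-{[7-(benzyloxy)-2,2,5-trimethyl-4-oxochroman-6-yl]oxy}-3-formyl-4-methoxy-6-methylbenzoate
Product: 23 3-formyl-2-[(7-hydroxy-2,2,5-trimethyl-4-oxochroman-6-yl)oxy]-4-methoxy-6-methylbenzoic acid
Conditions: H2 (1 atm), 10% Pd/C, EtOAc, rt, stopped after 2 equiv H2
Reagents that add atoms: none
Why: Hydrogenolysis of a benzyl ester and a phenolic benzyl ether is fast. The formyl group, flanked by two ortho substituents on an electron-rich ring, and the chromanone carbonyl should be reduced much more slowly in ethyl acetate at 1 atm, as in debenzylations of formyl-bearing depsides.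

**Step 13**
Reactants: 23 3-formyl-2-[(7-hydroxy-2,2,5-trimethyl-4-oxochroman-6-yl)oxy]-4-methoxy-6-methylbenzoic acid
Product: 24 O-methylmollicellin A (the target with its ring A hydroxyl as methyl ether)
Conditions: DCC, DMAP (cat.), CH2Cl2 (0.005 M), 0 °C → rt
Reagents that add atoms: none
Why: Carbodiimide lactonisation of a 2-(2-hydroxyaryloxy)benzoic acid is the classical depsidone ring closure. The only free phenol is O7, and irreversible activation under dilution avoids the unfavourable phenoxide/alkoxide ester equilibrium.

**Step 14**
Reactants: 24 O-methylmollicellin A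
Product: 25 mollicellin A
Conditions: BCl3, CH2Cl2, −78 → 0 °C; then H2O
Reagents that add atoms: none
Why: BCl3 chelated between the formyl oxygen and the ortho methoxy group should cleave only that methyl ether, the standard selective demethylation ortho to a carbonyl. The lactone and the chromanone ring are not expected to react at low temperature.

## Compound list

1 | 2,4-dihydroxy-6-methylbenzaldehyde | Cc1cc(O)cc(O)c1C=O | starting material
2 | 2,4-dihydroxy-6-methylphenyl formate | Cc1cc(O)cc(O)c1OC=O | intermediate (not isolated)
3 | 6-methylbenzene-1,2,4-triol | Cc1cc(O)cc(O)c1O | intermediate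
4 | 3-methylbut-2-enoic acid | CC(C)=CC(=O)O | starting material
5 | 3-methyl-1-(2,4,5-trihydroxy-6-methylphenyl)but-2-en-1-one | CC(C)=CC(=O)c1c(C)c(O)c(O)cc1O | intermediate (not isolated)
6 | 6,7-dihydroxy-2,2,5-trimethylchroman-4-one | CC1(C)CC(=O)c2c(C)c(O)c(O)cc2O1 | intermediate
7 | 7-(benzyloxy)-6-hydroxy-2,2,5-trimethylchroman-4-one | CC1(C)CC(=O)c2c(C)c(O)c(OCc3ccccc3)cc2O1 | intermediate
8 | trichloroethylene | ClC=C(Cl)Cl | starting material
9 | 7-(benzyloxy)-6-{[(E)-1,2-dichloroethenyl]oxy}-2,2,5-trimethylchroman-4-one | CC1(C)CC(=O)c2c(C)c(O/C(Cl)=C\Cl)c(OCc3ccccc3)cc2O1 | intermediate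
10 | {[7-(benzyloxy)-6-{[(E)-1,2-dichloroethenyl]oxy}-2,2,5-trimethyl-2H-chromen-4-yl]oxy}(tert-butyl)dimethylsilane | CC1(C)C=C(O[Si](C)(C)C(C)(C)C)c2c(C)c(O/C(Cl)=C\Cl)c(OCc3ccccc3)cc2O1 | intermediate
11 | benzyl chloroformate | O=C(Cl)OCc1ccccc1 | starting material
12 | {[7-(benzyloxy)-6-[(chloroethynyl)oxy]-2,2,5-trimethyl-2H-chromen-4-yl]oxy}(tert-butyl)dimethylsilane | CC1(C)C=C(O[Si](C)(C)C(C)(C)C)c2c(C)c(OC#CCl)c(OCc3ccccc3)cc2O1 | intermediate (not isolated)
13 | lithium acetylide of 7-(benzyloxy)-4-[(tert-butyldimethylsilyl)oxy]-6-(ethynyloxy)-2,2,5-trimethyl-2H-chromene | CC1(C)C=C(O[Si](C)(C)C(C)(C)C)c2c(C)c(OC#C[Li])c(OCc3ccccc3)cc2O1 | intermediate (not isolated)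
14 | benzyl 3-({7-(benzyloxy)-4-[(tert-butyldimethylsilyl)oxy]-2,2,5-trimethyl-2H-chromen-6-yl}oxy)prop-2-ynoate | CC1(C)C=C(O[Si](C)(C)C(C)(C)C)c2c(C)c(OC#CC(=O)OCc3ccccc3)c(OCc3ccccc3)cc2O1 | intermediate
15 | 4-hydroxy-6-methyl-2H-pyran-2-one | CC1=CC(O)=CC(=O)O1 | starting material
16 | N-[(4-chloro-6-methyl-2-oxo-2H-pyran-3-yl)methylidene]-N-methylmethanaminium chloride | CC1=CC(Cl)=C(C=[N+](C)C)C(=O)O1.[Cl-] | intermediate (not isolated)
17 | 4-chloro-6-methyl-2-oxo-2H-pyran-3-carbaldehyde | CC1=CC(Cl)=C(C=O)C(=O)O1 | intermediate
18 | 4-methoxy-6-methyl-2-oxo-2H-pyran-3-carbaldehyde | CC1=CC(OC)=C(C=O)C(=O)O1 | intermediate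
19 | 3-(dimethoxymethyl)-4-methoxy-6-methyl-2H-pyran-2-one | CC1=CC(OC)=C(C(OC)OC)C(=O)O1 | intermediate
20 | benzyl 5-({7-(benzyloxy)-4-[(tert-butyldimethylsilyl)oxy]-2,2,5-trimethyl-2H-chromen-6-yl}oxy)-4-(dimethoxymethyl)-8-methoxy-1-methyl-3-oxo-2-oxabicyclo[2.2.2]octa-5,7-diene-6-carboxylate (racemic; bridgeheads fixed relative to each other by the bicycle) | CC12OC(=O)C(C(OC)OC)(C(OC)=C1)C(Oc1c(C)c3c(cc1OCc4ccccc4)OC(C)(C)C=C3O[Si](C)(C)C(C)(C)C)=C2C(=O)OCc1ccccc1 | intermediate (not isolated)
21 | benzyl 2-({7-(benzyloxy)-4-[(tert-butyldimethylsilyl)oxy]-2,2,5-trimethyl-2H-chromen-6-yl}oxy)-3-(dimethoxymethyl)-4-methoxy-6-methylbenzoate | Cc1cc(OC)c(C(OC)OC)c(Oc2c(C)c3c(cc2OCc4ccccc4)OC(C)(C)C=C3O[Si](C)(C)C(C)(C)C)c1C(=O)OCc1ccccc1 | intermediate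
22 | benzyl 2-{[7-(benzyloxy)-2,2,5-trimethyl-4-oxochroman-6-yl]oxy}-3-formyl-4-methoxy-6-methylbenzoate | Cc1cc(OC)c(C=O)c(Oc2c(C)c3c(cc2OCc4ccccc4)OC(C)(C)CC3=O)c1C(=O)OCc1ccccc1 | intermediate
23 | 3-formyl-2-[(7-hydroxy-2,2,5-trimethyl-4-oxochroman-6-yl)oxy]-4-methoxy-6-methylbenzoic acid | Cc1cc(OC)c(C=O)c(Oc2c(C)c3c(cc2O)OC(C)(C)CC3=O)c1C(=O)O | intermediate
24 | O-methylmollicellin A (depsidone lactone with methoxy and formyl on ring A) | Cc1cc(OC)c(C=O)c2c1C(=O)Oc1cc3c(c(C)c1O2)C(=O)CC(C)(C)O3 | intermediate
25 | mollicellin A | Cc1cc(O)c(C=O)c2c1C(=O)Oc1cc3c(c(C)c1O2)C(=O)CC(C)(C)O3 | target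

## Step count and risk

Total: 14 steps. Longest linear sequence: 11 steps (steps 1–6, then 10–14); the pyrone branch (steps 7–9) joins at step 10.

**Step 10 (key step, proposed new method).** The cycloaddition may not occur below the temperature at which the push-pull alkyne oligomerises or the enol ether and acetal degrade. The steric clash between the acetal-bearing C3 and the aryloxy-bearing alkyne carbon may also divert bond formation to the reversed orientation. The fallback uses known chemistry (directed lithiation and nucleophilic aromatic substitution); it sets out from phenol 7 and rejoins the route at 22.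
- 1-Fluoro-3-methoxy-5-methylbenzene F1 would be lithiated between fluorine and methoxy (n-BuLi, THF, −78 °C) and formylated with DMF to 2-fluoro-6-methoxy-4-methylbenzaldehyde F2.
- F2 would be protected as 2-(dimethoxymethyl)-1-fluoro-3-methoxy-5-methylbenzene F3 (HC(OMe)3, MeOH, TsOH).
- F3 would be lithiated ortho to fluorine with LiTMP at −78 °C and acylated with benzyl chloroformate 11 to give benzyl 2-fluoro-3-(dimethoxymethyl)-4-methoxy-6-methylbenzoate F4.
- F4 would be hydrolysed (1 M HCl, THF) to benzyl 2-fluoro-3-formyl-4-methoxy-6-methylbenzoate F5.
- The fluoride of F5, activated by the ortho formyl and ortho ester groups, would be displaced by the phenoxide of 7 (K2CO3, DMF, 80 °C) to give 22 directly.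

The ketone needs no mask on this path and steps 4–10 are bypassed, at the price of building ring A by two successive metalations.

**Step 6.** The acetylide may add a second time to the new ynoate, the alkyllithium may attack silicon, or the electron-rich ynoate may be hydrated on work-up. The fallback sets out from 10 (through acetylide 13, made as in step 6) and returns at 14. Acetylide 13 would be quenched with dry CO2 at −78 °C to give lithium 3-({7-(benzyloxy)-4-[(tert-butyldimethylsilyl)oxy]-2,2,5-trimethyl-2H-chromen-6-yl}oxy)prop-2-ynoate F6. This carboxylate, which cannot be acylated further, would be O-alkylated with benzyl bromide in DMF without liberating the free acid, giving 14.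

**Step 2.** Acylation may take place at the other free position (between the two hydroxyls), or the electron-rich triol may be degraded oxidatively in hot acid. The fallback sets out from 3 and returns at 6. A Hoesch reaction of 3 with acetonitrile (ZnCl2, HCl, Et2O, 0 °C; then hot water), which is run cold and is strongly selective for the position para to a hydroxyl, would give 1-(2,4,5-trihydroxy-6-methylphenyl)ethan-1-one F7. Kabbe condensation of F7 with acetone and pyrrolidine (EtOH, reflux, Ar) would then close the chromanone 6 under basic conditions.

**Step 12.** The formyl group may be over-reduced to the benzylic alcohol or methyl group during debenzylation. The fallback reorders the unmasking; it sets out from 21 and returns at 24.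
- Buffered fluoride (TBAF, AcOH, THF, 0 °C) would cleave only the silyl enol ether, giving benzyl 2-{[7-(benzyloxy)-2,2,5-trimethyl-4-oxochroman-6-yl]oxy}-3-(dimethoxymethyl)-4-methoxy-6-methylbenzoate F8.
- Hydrogenolysis (H2, Pd/C, EtOAc, solid NaHCO3), with the aldehyde still an acetal, would give 3-(dimethoxymethyl)-2-[(7-hydroxy-2,2,5-trimethyl-4-oxochroman-6-yl)oxy]-4-methoxy-6-methylbenzoic acid F9.
- DCC lactonisation would give O-methylmollicellin A dimethyl acetal F10.
- Aqueous acid (1 M HCl, THF) would release the aldehyde to give 24.

## Further compounds

F1 | step 10 | 1-fluoro-3-methoxy-5-methylbenzene | COc1cc(C)cc(F)c1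
F2 | step 10 | 2-fluoro-6-methoxy-4-methylbenzaldehyde | COc1cc(C)cc(F)c1C=O
F3 | step 10 | 2-(dimethoxymethyl)-1-fluoro-3-methoxy-5-methylbenzene | COc1cc(C)cc(F)c1C(OC)OC
F4 | step 10 | benzyl 2-fluoro-3-(dimethoxymethyl)-4-methoxy-6-methylbenzoate | COc1cc(C)c(C(=O)OCc2ccccc2)c(F)c1C(OC)OC
F5 | step 10 | benzyl 2-fluoro-3-formyl-4-methoxy-6-methylbenzoate | COc1cc(C)c(C(=O)OCc2ccccc2)c(F)c1C=O
F6 | step 6 | lithium 3-({7-(benzyloxy)-4-[(tert-butyldimethylsilyl)oxy]-2,2,5-trimethyl-2H-chromen-6-yl}oxy)prop-2-ynoate | CC1(C)C=C(O[Si](C)(C)C(C)(C)C)c2c(C)c(OC#CC(=O)[O-])c(OCc3ccccc3)cc2O1.[Li+]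
F7 | step 2 | 1-(2,4,5-trihydroxy-6-methylphenyl)ethan-1-one | CC(=O)c1c(C)c(O)c(O)cc1O
F8 | step 12 | benzyl 2-{[7-(benzyloxy)-2,2,5-trimethyl-4-oxochroman-6-yl]oxy}-3-(dimethoxymethyl)-4-methoxy-6-methylbenzoate | Cc1cc(OC)c(C(OC)OC)c(Oc2c(C)c3c(cc2OCc4ccccc4)OC(C)(C)CC3=O)c1C(=O)OCc1ccccc1
F9 | step 12 | 3-(dimethoxymethyl)-2-[(7-hydroxy-2,2,5-trimethyl-4-oxochroman-6-yl)oxy]-4-methoxy-6-methylbenzoic acid | Cc1cc(OC)c(C(OC)OC)c(Oc2c(C)c3c(cc2O)OC(C)(C)CC3=O)c1C(=O)O
F10 | step 12 | O-methylmollicellin A dimethyl acetal | Cc1cc(OC)c(C(OC)OC)c2c1C(=O)Oc1cc3c(c(C)c1O2)C(=O)CC(C)(C)O3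
A1 | alternative 1 | 6,7-bis(benzyloxy)-4-methoxy-2,2,5-trimethylchroman (racemic) | COC1CC(C)(C)Oc2cc(OCc3ccccc3)c(OCc3ccccc3)c(C)c12
A2 | alternative 1 | 4,5-bis(benzyloxy)-2-hydroxy-6-methylbenzaldehyde | Cc1c(C=O)c(O)cc(OCc2ccccc2)c1OCc1ccccc1
A3 | alternative 1 | 2-methylpropene | CC(C)=C
A4 | alternative 2 | mollicellin A ethyl ether diethyl acetal | Cc1cc(OCC)c(C(OCC)OCC)c2c1C(=O)Oc1cc3c(c(C)c1O2)C(=O)CC(C)(C)O3
A5 | alternative 2 | 6-[(3,3-diethoxyprop-1-yn-1-yl)oxy]-2,2,5-trimethyl-4-oxochroman-7-yl but-2-ynoate | CC#CC(=O)Oc1cc2OC(C)(C)CC(=O)c2c(C)c1OC#CC(OCC)OCC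
A6 | alternative 2 | ethoxyacetylene | CCOC#C
A7 | alternative 3 | 6-bromo-2,2,5-trimethyl-4-oxochroman-7-yl 2,4-dihydroxy-6-methylbenzoate | Cc1cc(O)cc(O)c1C(=O)Oc1cc2OC(C)(C)CC(=O)c2c(C)c1Br
A8 | alternative 3 | 6-(2,4-dioxopentyl)-2,2-dimethyl-4H-1,3-dioxin-4-one | CC(=O)CC(=O)CC1=CC(=O)OC(C)(C)O1
A9 | alternative 3 | 6-bromo-7-hydroxy-2,2,5-trimethylchroman-4-one | CC1(C)CC(=O)c2c(C)c(Br)c(O)cc2O1
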